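## Structural features

Nortopsentin B is built from three aromatic heterocycles joined by two C–C single bonds: a central 1H-imidazole whose C2 carries C3 of a 6-bromo-1H-indole and whose C4 carries C3 of an unsubstituted 1H-indole. The molecule is planar and achiral, so there are no stereocentres, adjacent or otherwise, and every selectivity problem is one of regio- or chemoselectivity. Because the imidazole N–H tautomerises, the 2,4- and 2,5-descriptions are the same compound, but the two indoles are not equivalent: bromine must end up on C6 of exactly the one bound to imidazole C2. The fragile features are the aryl C–Br bond (hydrogenolysis, alkyllithium exchange, insertion of low-valent palladium), the three acidic N–H groups, and the electron-rich indole C2=C3 bonds, which are sensitive to oxidants and to acid in the presence of aldehydes. The real difficulty is therefore the unsymmetrical assembly: two nearly identical indol-3-yl groups must be placed on defined imidazole carbons while the halogen survives every step. The key step exploits that C3 of the unsubstituted indole lies between its benzo carbon C3a and imidazole C4, so that in the ring-opened form it is a CH2 flanked by two aromatic rings and the most acidic C–H present, while C2 is a lone CH bound to N1 and can be delivered as the terminal carbon of an isocyanide on the ortho carbon.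

## Logic of the disconnections

17 ⇒ 16. The two N–CH2 bonds that hold the silylethoxymethyl groups on imidazole N1 and on the bromoindole nitrogen are cut first. The groups are needed because the preceding ring closure uses a strong amide base: free N–H groups would consume it and, as N-anions, would suppress the C–H acidity on which the closure depends. The forward step must free an indole and an imidazole nitrogen in one operation, without touching C–Br and without letting the released formaldehyde attack the indoles.

16 ⇒ 13 (through 14 and 15). The C2–C3 bond of the unsubstituted indole is cut, which opens its pyrrole ring: C3 becomes a CH2 between the benzene ring and imidazole C4, and C2 becomes an isocyanide carbon on the ortho position. After this cut only one indole remains, so the two indoles of 17 cannot be confused and the bromine sits on the only one present. The isocyanide carbon is already at the oxidation level of C2–H. The forward step must deprotonate the CH2 in preference to every ring C–H, must not add the base to the isocyanide, and must leave C–Br alone.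

13 ⇒ 12 ⇒ 11 ⇒ 10. No skeletal bond is cut: the isocyanide is traced to the formamide, the formamide to the primary amine, and the amine to a nitro group. Nitro is the only form of this nitrogen that can be carried through the imidazole synthesis, because the free amine would condense with the ketone of 8 to a 2-substituted indole. The forward reduction must spare C–Br and the N,O-acetals, which excludes catalytic hydrogenation.

10 ⇒ 9. The N1–CH2 bond of the imidazole protecting group is cut. This nitrogen only exists once the imidazole is formed, so it is protected separately. The forward alkylation must not generate a carbanion at the nitrobenzylic CH2, whose acidity is estimated to approach that of the azole N–H, and it should favour the nitrogen remote from the benzyl group.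

9 ⇒ 4 + 8. The imidazole is cut at N1–C5 and N3–C4: C2 and both nitrogens stay with the amidine fragment, and C4, C5 and the benzyl group stay with the haloketone. This splits the molecule into two fragments of similar size, each one or two steps from a purchasable compound. The substitution pattern is fixed by which carbon of 8 carries bromine and which is the carbonyl. N-Alkylation must be faster than enolisation of the doubly activated CH2 of 8.

4 ⇒ 2 (through 3). One C–N bond of the amidine is cut, leaving the nitrile as the acyl-level precursor. The forward addition needs an electrophilic nitrile carbon, so the indole nitrogen must already be alkylated and cannot form a deactivating indolide.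

2 ⇒ 1. The N–CH2 bond of the indole protecting group is cut. It is installed at the very start so that the less acidic indole N–H never has to be deprotonated in the presence of the nitrobenzylic CH2. A double protection at the stage of 9 would do exactly that.

8 ⇒ 5 (through 6 and 7). The C–C bond between the carbonyl carbon and the CH2Br carbon is cut, a one-carbon homologation of a carboxylic acid. This places the halogen unambiguously on the terminal carbon, whereas brominating the corresponding methyl ketone would attack the benzylic carbon. The acyl activation must work without amine base, which would turn 6 into a ketene.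

## Other disconnections considered

Alternative 1: The cut runs through N1–C7a and C3–C3a of the unsubstituted indole, so that its whole benzo ring is delivered as an aryne.
- Forward step: the silyl triflate A3 and CsF would release the aryne in the presence of the N-tosylaminomethyl ketone A2, whose ketone sits on imidazole C4. The sulfonamide nitrogen adds to the aryne, the resulting aryl anion closes on the carbonyl, and loss of water gives the N-tosylindole A1.
- In its favour: two bonds and one ring form in a single operation, the aryne is symmetrical, and fluoride conditions use neither strong base nor transition metal, so the C–Br bond is safe.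
- Against it here: A2 needs an imidazol-4-yl bromomethyl ketone already carrying the bromoindole, a longer imidazole synthesis than one amidine condensation. The aryne is an indiscriminate electrophile, and the basic imidazole N3 competes with the sulfonamide. The carbamate on the bromoindole is not secure towards fluoride at the temperatures aryne generation may need. Three different nitrogen protecting groups call for two or three unmasking operations.
- Comparison: in bonds formed per step this alternative is the better plan (two against one), and in mildness towards the bromide it is the equal of the chosen one. Both close the pyrrole ring by a carbanion attacking an electrophilic carbon, but in 13 the nucleophile is generated at the one acidic CH2, whereas here selectivity depends on which nucleophile catches the aryne first. On step economy the chosen plan should be ahead, because 13 is three routine steps from a nitro group and 16 is unmasked in one operation.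

Alternative 2: The cut goes through N1–C2 and C3–C3a of the 6-bromoindole.
- Forward step: 5-bromo-2-iodoaniline A6 and the imidazol-2-yl silylalkyne A5 would be joined by Pd(OAc)2 with LiCl and K2CO3 (Larock heteroannulation). Oxidative addition at C–I, alkyne insertion that places the bulky silyl group next to nitrogen, and C–N reductive elimination give the 2-silylindole A4.
- In its favour: it is the most convergent of the four plans, it forms two bonds and a ring in one step, the bromine position is fixed by the choice of A6, and the silyl group could leave in the same fluoride treatment that removes the SEM groups.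
- Against it here: zerovalent palladium at elevated temperature must distinguish C–I from C–Br in A6 and must not insert into the C–Br bond of A4 once formed, so oligomerisation is a standing risk. A5 requires the other indole to be attached to the imidazole first, followed by a Sonogashira coupling at a 2-haloimidazole. N3 of the alkynylimidazole can bind the catalyst.
- Comparison: on convergence and on bonds per step this alternative is better than the chosen plan, and on the end game it is its equal if protodesilylation and SEM removal merge. On chemoselectivity at bromine the chosen plan is stronger, because no transition metal ever meets the C–Br bond and a lithium amide does not exchange with it. Step counts should be similar, since the gain from the annulation is spent on making A5.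

Alternative 3: The cut is N1–C7a of the 6-bromoindole alone.
- Forward step: the primary enamine A8, whose amino group must lie cis to the 4-bromo-2-iodophenyl ring, would be cyclised with CuI, a 1,2-diamine ligand and K3PO4 (Ullmann–Goldberg N-arylation) to the N–H indole A7.
- In its favour: copper–diamine catalysts couple aryl iodides under conditions where aryl bromides react far more slowly, the base is mild, no isocyanide is handled, and the new indole N–H needs no protecting group.
- Against it here: A8 is a push–pull enamine whose resting geometry should be the hydrogen-bonded one, with NH2 turned towards imidazole N3, so cyclisation depends on isomerisation through the imine tautomer. The same N3/NH2 pair can chelate and sequester copper. A8 also needs a 4-bromo-2-iodophenylacetic acid-derived amidine and a one-carbon enamine homologation, which are less accessible than 1 and 5.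
- Comparison: in bonds and rings formed the two key steps are equal (one bond, one ring), and the protecting-group burden is equal (two SEM groups). In mildness and in avoiding an isocyanide this alternative is the better one. The chosen plan is better on halogen safety, since it needs no kinetic discrimination between two carbon–halogen bonds, and on precursor access. The alternative would take about the same number of steps or slightly more.

Key step: step 9

Remark: SEM stands for [2-(trimethylsilyl)ethoxy]methyl; 9 and 17 are drawn as one imidazole N–H tautomer, the other tautomer being the same compound.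

## Route

Step 1
Reactants: 1 6-bromo-1H-indole-3-carbonitrile
Product: 2 6-bromo-1-SEM-indole-3-carbonitrile
Conditions: NaH, SEMCl, DMF, 0 °C → rt
Reagents that add atoms: SEMCl, 2-(trimethylsilyl)ethoxymethyl chloride, C[Si](C)(C)CCOCCl
Why: The 3-cyano group makes the indole N–H acidic, so NaH gives the N-anion cleanly and the chloromethyl ether alkylates nitrogen (SN2 N-alkylation of an indolide). Protecting this nitrogen before the nitroarene enters avoids a later double alkylation in which hydride would meet an acidic nitrobenzylic CH2, and it keeps the nitrile electrophilic for step 2.

Step 2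
Reactants: 2 6-bromo-1-SEM-indole-3-carbonitrile
Product: 4 6-bromo-1-SEM-indole-3-carboximidamide hydrochloride, via lithium N,N'-bis(trimethylsilyl)amidinate 3 (not isolated)
Conditions: LiN(SiMe3)2, THF, 0 °C → rt; then HCl (3 equiv, 2 M in Et2O), 0 °C
Reagents that add atoms: LiN(SiMe3)2, [Li+].C[Si](C)(C)[N-][Si](C)(C)C (second amidine nitrogen); hydrogen chloride, Cl (chloride of the salt)
Why: Addition of a lithium silylamide to a nitrile without alpha hydrogens gives the N-silylated amidinate, and acid strips both silyl groups to leave the amidinium chloride (silylamide route to amidines). With N1 alkylated no indolide forms to deactivate the nitrile; the SEM group, the aryl bromide and indole C2–H are inert to this weak hindered base, and brief cold stoichiometric HCl should not cleave the N,O-acetal.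

Step 3
Reactants: 5 (2-nitrophenyl)acetic acid
Product: 8 1-bromo-3-(2-nitrophenyl)propan-2-one, via (2-nitrophenyl)acetyl chloride 6 (not isolated), via 1-diazo-3-(2-nitrophenyl)propan-2-one 7 (not isolated)
Conditions: (COCl)2, cat. DMF, CH2Cl2, 0 °C → rt, concentrate; Me3SiCHN2, THF/MeCN, 0 °C; 48% aq HBr, 0 °C
Reagents that add atoms: trimethylsilyldiazomethane, C[Si](C)(C)C=[N+]=[N-] (the new CH2 carbon); hydrogen bromide, Br
Why: Arndt–Eistert-type acylation of the non-explosive silyl diazomethane by the acid chloride gives the diazoketone with loss of silicon as its chloride, and HBr protonates the diazo carbon and displaces dinitrogen to give the bromomethyl ketone. No amine base is used, so the acidic benzylic CH2 of 6 is not turned into a ketene, and bromine can only end up on the former diazo carbon.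

Step 4
Reactants: 4 6-bromo-1-SEM-indole-3-carboximidamide hydrochloride; 8 1-bromo-3-(2-nitrophenyl)propan-2-one
Product: 9 2-(6-bromo-1-SEM-indol-3-yl)-4-(2-nitrobenzyl)-1H-imidazole
Conditions: KHCO3, THF/H2O 4:1, reflux, 8 added slowly
Reagents that add atoms: none
Why: Condensation of an amidine with an alpha-haloketone: one amidine nitrogen displaces bromide, the other closes on the ketone and loss of water aromatises, placing the indolyl group at C2 and the nitrobenzyl group at C4 by construction. Bicarbonate with slow addition of 8 keeps free amidine in excess so that N-alkylation should outrun enolisation of the acidic ArCH2C(O) unit; the nitrogen is kept as nitro because an ortho amino group would close onto this ketone.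

Step 5
Reactants: 9 2-(6-bromo-1-SEM-indol-3-yl)-4-(2-nitrobenzyl)-1H-imidazole
Product: 10 2-(6-bromo-1-SEM-indol-3-yl)-4-(2-nitrobenzyl)-1-SEM-imidazole
Conditions: SEMCl, iPr2NEt, CH2Cl2, 0 °C → rt
Reagents that add atoms: SEMCl, 2-(trimethylsilyl)ethoxymethyl chloride, C[Si](C)(C)CCOCCl
Why: N-Alkylation of the neutral imidazole with a tertiary amine as acid scavenger generates no anion, so the nitrobenzylic CH2 is not deprotonated. The less hindered nitrogen, next to C5–H and remote from the benzyl group, should react preferentially; any N3 isomer would be removed by chromatography and would in any case lead to the same target.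

Step 6
Reactants: 10 2-(6-bromo-1-SEM-indol-3-yl)-4-(2-nitrobenzyl)-1-SEM-imidazole
Product: 11 2-{[2-(6-bromo-1-SEM-indol-3-yl)-1-SEM-imidazol-4-yl]methyl}aniline
Conditions: Fe powder, NH4Cl, EtOH/H2O 4:1, 75 °C
Reagents that add atoms: none
Why: Bechamp-type reduction by zerovalent iron under nearly neutral conditions converts the nitro group to the amine by electron transfer and, unlike palladium-catalysed hydrogenation, does not cleave the aryl C–Br bond; the SEM acetals and the imidazole are stable.

Step 7
Reactants: 11 2-{[2-(6-bromo-1-SEM-indol-3-yl)-1-SEM-imidazol-4-yl]methyl}aniline
Product: 12 N-(2-{[2-(6-bromo-1-SEM-indol-3-yl)-1-SEM-imidazol-4-yl]methyl}phenyl)formamide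
Conditions: HCO2Ac (preformed from Ac2O/HCO2H, 55 °C), THF, 0 °C → rt
Reagents that add atoms: acetic formic anhydride, CC(=O)OC=O (formyl group)
Why: The mixed anhydride transfers its formyl group, the more electrophilic and less hindered acyl, to the aniline nitrogen (N-formylation); the tertiary imidazole nitrogen cannot be acylated irreversibly.

Step 8
Reactants: 12 N-(2-{[2-(6-bromo-1-SEM-indol-3-yl)-1-SEM-imidazol-4-yl]methyl}phenyl)formamide
Product: 13 2-{[2-(6-bromo-1-SEM-indol-3-yl)-1-SEM-imidazol-4-yl]methyl}phenyl isocyanide
Conditions: POCl3, Et3N, CH2Cl2, −20 → 0 °C
Reagents that add atoms: none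
Why: Dehydration of a formanilide to the isocyanide by O-phosphorylation and amine-induced elimination. The medium stays basic, so the SEM groups survive; the isocyanide is purified on base-washed silica and used promptly.

Step 9
Reactants: 13 2-{[2-(6-bromo-1-SEM-indol-3-yl)-1-SEM-imidazol-4-yl]methyl}phenyl isocyanide
Product: 16 2-(6-bromo-1-SEM-indol-3-yl)-4-(1H-indol-3-yl)-1-SEM-imidazole (bis-SEM nortopsentin B), via benzylic organolithium 14 (not isolated), via N-lithioindole 15 (not isolated)
Conditions: lithium 2,2,6,6-tetramethylpiperidide (1.2 equiv, from n-BuLi and 2,2,6,6-tetramethylpiperidine), THF, −78 °C → rt, 13 added to the base; aq NH4Cl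
Reagents that add atoms: none
Why: This is the Ito–Saegusa indole synthesis, an intramolecular alpha-addition of a benzylic carbanion to an ortho isocyanide; the closest known reaction type is the lithium amide cyclisation of ortho-alkylphenyl isocyanides to 3-substituted indoles. The hindered amide removes a proton from the CH2 between the isocyanophenyl ring and imidazole C4 to give 14, whose carbon attacks the terminal, carbene-like isocyanide carbon in a 5-endo-dig closure that forms C2–C3 and the pyrrole ring; the resulting 2-lithio-3H-indole passes by amine-relayed proton transfer from C3 to C2 into the aromatic N-lithioindole 15, which the quench protonates to 16. No stereocentre is created. The selectivity needed is deprotonation at the diarylmethane carbon and not at imidazole C5, at C2 of the bromoindole or ortho to bromine: this is the only C–H stabilised by two aromatic rings and by the isocyano group, the competing sites are sp2 C–H bonds that normally need alkyllithiums, and because the amine shuttles protons while the ring closure is irreversible any misplaced lithium should be funnelled to 14. SEM is used on both nitrogens because it removes N–H acidity without acidifying the neighbouring ring C–H as a carbamate or sulfonyl group would. The piperidide is preferred to LiN(iPr)2 because it does not add to the isocyanide carbon, the usual failure when the benzylic position is secondary; lithium amides do not exchange with the aryl bromide, and only a small excess is used, with quenching as soon as closure is complete, to avoid aryne formation. The isocyanide carbon arrives at the correct oxidation level, so C2 carries hydrogen and nothing has to be removed afterwards.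

Step 10
Reactants: 16 2-(6-bromo-1-SEM-indol-3-yl)-4-(1H-indol-3-yl)-1-SEM-imidazole
Product: 17 nortopsentin B, 2-(6-bromo-1H-indol-3-yl)-4-(1H-indol-3-yl)-1H-imidazole
Conditions: Bu4NF (1 M in THF, excess), H2NCH2CH2NH2, THF, 65 °C
Reagents that add atoms: none
Why: Fluoride attacks silicon and each SEM group fragments to fluorotrimethylsilane, ethylene and formaldehyde, freeing the indole and imidazole nitrogens (fluoride-induced beta-elimination of a 2-silylethyl ether). Ethylenediamine traps the formaldehyde as an aminal so that it cannot hydroxymethylate the electron-rich indoles, and neither reagent affects the aryl bromide.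

## Compound list

1 | 6-bromo-1H-indole-3-carbonitrile | N#Cc1c[nH]c2cc(Br)ccc12 | starting material
2 | 6-bromo-1-SEM-indole-3-carbonitrile | N#Cc1cn(COCC[Si](C)(C)C)c2cc(Br)ccc12 | intermediate
3 | lithium N,N'-bis(trimethylsilyl)-6-bromo-1-SEM-indole-3-carboximidamidate | C[Si](C)(C)N=C(N([Li])[Si](C)(C)C)c1cn(COCC[Si](C)(C)C)c2cc(Br)ccc12 | intermediate (not isolated)
4 | 6-bromo-1-SEM-indole-3-carboximidamide hydrochloride | Cl.NC(=N)c1cn(COCC[Si](C)(C)C)c2cc(Br)ccc12 | intermediate
5 | (2-nitrophenyl)acetic acid | O=C(O)Cc1ccccc1[N+](=O)[O-] | starting material
6 | (2-nitrophenyl)acetyl chloride | O=C(Cl)Cc1ccccc1[N+](=O)[O-] | intermediate (not isolated)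
7 | 1-diazo-3-(2-nitrophenyl)propan-2-one | [N-]=[N+]=CC(=O)Cc1ccccc1[N+](=O)[O-] | intermediate (not isolated)
8 | 1-bromo-3-(2-nitrophenyl)propan-2-one | O=C(CBr)Cc1ccccc1[N+](=O)[O-] | intermediate
9 | 2-(6-bromo-1-SEM-indol-3-yl)-4-(2-nitrobenzyl)-1H-imidazole | O=[N+]([O-])c1ccccc1Cc1c[nH]c(-c2cn(COCC[Si](C)(C)C)c3cc(Br)ccc23)n1 | intermediate
10 | 2-(6-bromo-1-SEM-indol-3-yl)-4-(2-nitrobenzyl)-1-SEM-imidazole | O=[N+]([O-])c1ccccc1Cc1cn(COCC[Si](C)(C)C)c(-c2cn(COCC[Si](C)(C)C)c3cc(Br)ccc23)n1 | intermediate
11 | 2-{[2-(6-bromo-1-SEM-indol-3-yl)-1-SEM-imidazol-4-yl]methyl}aniline | Nc1ccccc1Cc1cn(COCC[Si](C)(C)C)c(-c2cn(COCC[Si](C)(C)C)c3cc(Br)ccc23)n1 | intermediate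
12 | N-(2-{[2-(6-bromo-1-SEM-indol-3-yl)-1-SEM-imidazol-4-yl]methyl}phenyl)formamide | O=CNc1ccccc1Cc1cn(COCC[Si](C)(C)C)c(-c2cn(COCC[Si](C)(C)C)c3cc(Br)ccc23)n1 | intermediate
13 | 2-{[2-(6-bromo-1-SEM-indol-3-yl)-1-SEM-imidazol-4-yl]methyl}phenyl isocyanide | [C-]#[N+]c1ccccc1Cc1cn(COCC[Si](C)(C)C)c(-c2cn(COCC[Si](C)(C)C)c3cc(Br)ccc23)n1 | intermediate
14 | benzylic organolithium of 13 (lithium on the CH between the isocyanophenyl ring and imidazole C4) | [Li]C(c1ccccc1[N+]#[C-])c1cn(COCC[Si](C)(C)C)c(-c2cn(COCC[Si](C)(C)C)c3cc(Br)ccc23)n1 | intermediate (not isolated)
15 | N-lithio derivative of 16 (lithium on the new indole nitrogen) | [Li]n1cc(-c2cn(COCC[Si](C)(C)C)c(-c3cn(COCC[Si](C)(C)C)c4cc(Br)ccc34)n2)c2ccccc21 | intermediate (not isolated)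
16 | 2-(6-bromo-1-SEM-indol-3-yl)-4-(1H-indol-3-yl)-1-SEM-imidazole (bis-SEM nortopsentin B) | Brc1ccc2c(-c3nc(-c4c[nH]c5ccccc45)cn3COCC[Si](C)(C)C)cn(COCC[Si](C)(C)C)c2c1 | intermediate
17 | nortopsentin B, 2-(6-bromo-1H-indol-3-yl)-4-(1H-indol-3-yl)-1H-imidazole | Brc1ccc2c(-c3nc(-c4c[nH]c5ccccc45)c[nH]3)c[nH]c2c1 | target

## Step count and least certain steps

Total step count: 10. Longest linear sequence: 9 steps (1 → 17 through steps 1, 2 and 4 to 10); step 3 is the one-step side branch from 5.

Step 9 (key step). The most likely failures are:
- addition of the amide base to the isocyanide carbon;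
- metalation ortho to bromine followed by aryne formation on warming;
- attack of the carbanion on the isocyanide of a second molecule;
- sluggish ring closure of a carbanion that is more stabilised than a simple ortho-tolyl anion.

Fallback: give up the isocyanide closure and bring the second indole in preformed. Setting out from 4, the bicarbonate condensation of step 4 would be run with 2-bromo-1-(1H-indol-3-yl)ethan-1-one F1 (a purchasable haloketone). This should give 2-(6-bromo-1-SEM-indol-3-yl)-4-(1H-indol-3-yl)-1H-imidazole F2, and the fluoride and ethylenediamine treatment of step 10 would remove its single SEM group and return to the route at 17.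

Step 4. The doubly activated CH2 of 8 may be enolised by the amidine. Self-alkylation or a Favorskii-type closure would then compete with N-alkylation and erode the yield. Fallback: the keto ester route to imidazoles (Davidson-type), in which no base stronger than a carboxylate meets 8. Setting out from 2, hydrolysis of the nitrile (KOH, EtOH/H2O, reflux, then AcOH) would give 6-bromo-1-SEM-indole-3-carboxylic acid F3. O-Alkylation of its caesium salt with 8 (Cs2CO3, DMF, rt) would give 3-(2-nitrophenyl)-2-oxopropyl 6-bromo-1-SEM-indole-3-carboxylate F4. Heating F4 with excess NH4OAc in xylene at 140 °C would close the imidazole and return to the route at 9.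

Step 2. The nitrile is an enaminonitrile and may add the silylamide slowly, and the acidic work-up could partly remove the SEM group. Fallback: the amidoxime route. Setting out from 2, NH2OH (50% aq, EtOH, 80 °C) would give (Z)-6-bromo-N'-hydroxy-1-SEM-indole-3-carboximidamide F5. Ac2O in AcOH would give its O-acetate, (Z)-N'-acetoxy-6-bromo-1-SEM-indole-3-carboximidamide F6. N–O cleavage with Zn dust in AcOH, a reduction that spares C–Br, followed by HCl in Et2O, would return to the route at 4.

Step 10. Cleavage may be incomplete, because the imidazole SEM group responds to fluoride more slowly than the indole one, and it may stall at the N-hydroxymethyl stage. Fallback: acidolysis followed by base instead of fluoride. Setting out from 16, CF3CO2H in CH2Cl2 at rt would cleave both acetals to [2-(6-bromo-1-(hydroxymethyl)indol-3-yl)-4-(1H-indol-3-yl)imidazol-1-yl]methanol F7. Ethylenediamine in MeOH would then remove both hydroxymethyl groups as formaldehyde and return to the route at 17.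

## Further compounds

F1 | step 9 | 2-bromo-1-(1H-indol-3-yl)ethan-1-one (purchased reagent of the fallback) | O=C(CBr)c1c[nH]c2ccccc12
F2 | step 9 | 2-(6-bromo-1-SEM-indol-3-yl)-4-(1H-indol-3-yl)-1H-imidazole | Brc1ccc2c(-c3nc(-c4c[nH]c5ccccc45)c[nH]3)cn(COCC[Si](C)(C)C)c2c1
F3 | step 4 | 6-bromo-1-SEM-indole-3-carboxylic acid | O=C(O)c1cn(COCC[Si](C)(C)C)c2cc(Br)ccc12
F4 | step 4 | 3-(2-nitrophenyl)-2-oxopropyl 6-bromo-1-SEM-indole-3-carboxylate | O=C(COC(=O)c1cn(COCC[Si](C)(C)C)c2cc(Br)ccc12)Cc1ccccc1[N+](=O)[O-]
F5 | step 2 | (Z)-6-bromo-N'-hydroxy-1-SEM-indole-3-carboximidamide | N/C(=N\O)c1cn(COCC[Si](C)(C)C)c2cc(Br)ccc12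
F6 | step 2 | (Z)-N'-acetoxy-6-bromo-1-SEM-indole-3-carboximidamide | CC(=O)O/N=C(\N)c1cn(COCC[Si](C)(C)C)c2cc(Br)ccc12
F7 | step 10 | [2-(6-bromo-1-(hydroxymethyl)indol-3-yl)-4-(1H-indol-3-yl)imidazol-1-yl]methanol | OCn1cc(-c2nc(-c3c[nH]c4ccccc34)cn2CO)c2ccc(Br)cc21
A1 | alternative 1 | tert-butyl 6-bromo-3-[4-(1-tosylindol-3-yl)-1-SEM-imidazol-2-yl]indole-1-carboxylate | Brc1ccc2c(-c3nc(-c4cn(S(=O)(=O)c5ccc(C)cc5)c5ccccc45)cn3COCC[Si](C)(C)C)cn(C(=O)OC(C)(C)C)c2c1
A2 | alternative 1 | tert-butyl 6-bromo-3-[4-(N-tosylglycyl)-1-SEM-imidazol-2-yl]indole-1-carboxylate (N-tosylaminomethyl ketone on imidazole C4) | Cc1ccc(cc1)S(=O)(=O)NCC(=O)c1cn(COCC[Si](C)(C)C)c(n1)-c1cn(C(=O)OC(C)(C)C)c2cc(Br)ccc12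
A3 | alternative 1 | 2-(trimethylsilyl)phenyl trifluoromethanesulfonate | C[Si](C)(C)c1ccccc1OS(=O)(=O)C(F)(F)F
A4 | alternative 2 | 6-bromo-3-[4-(1-SEM-indol-3-yl)-1-SEM-imidazol-2-yl]-2-(trimethylsilyl)-1H-indole | C[Si](C)(C)c1[nH]c2cc(Br)ccc2c1-c1nc(-c2cn(COCC[Si](C)(C)C)c3ccccc23)cn1COCC[Si](C)(C)C
A5 | alternative 2 | 4-(1-SEM-indol-3-yl)-1-SEM-2-[(trimethylsilyl)ethynyl]imidazole | C[Si](C)(C)C#Cc1nc(-c2cn(COCC[Si](C)(C)C)c3ccccc23)cn1COCC[Si](C)(C)C
A6 | alternative 2 | 5-bromo-2-iodoaniline | Nc1cc(Br)ccc1I
A7 | alternative 3 | 6-bromo-3-[4-(1-SEM-indol-3-yl)-1-SEM-imidazol-2-yl]-1H-indole | Brc1ccc2c(-c3nc(-c4cn(COCC[Si](C)(C)C)c5ccccc45)cn3COCC[Si](C)(C)C)c[nH]c2c1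
A8 | alternative 3 | (E)-2-(4-bromo-2-iodophenyl)-2-[4-(1-SEM-indol-3-yl)-1-SEM-imidazol-2-yl]ethen-1-amine (NH2 cis to the aryl ring) | N/C=C(\c1ccc(Br)cc1I)c1nc(-c2cn(COCC[Si](C)(C)C)c3ccccc23)cn1COCC[Si](C)(C)C
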